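**Retrosynthetic overview**

1. Target 17 ← triacetate 16 (selective removal of the two aryl acetates) ← triol 15 ← silyl ether 14; the phenols carry no protecting group before this point.
2. Key disconnection at the side-chain C2′–C3′ bond: 14 ← organomagnesium/copper reagent from (R,Z)-bromide 6 (C3′–C15′) + 4-ethenyl-6-methyl-2H-pyran-2-one 10 (C1′, C2′ and all six future ring carbons), by 1,6-addition to the vinyl terminus and, in the same flask, methoxide-induced isomerisation of the 2-pyranone into the resorcinol.
3. Enabling feature: the resorcinol ring (C1–C6, chain on C5, meta to both C–OH) is a constitutional isomer of a 4-alkyl-6-methyl-2-pyranone. Pyranone C2 (C=O) and C6 (C–O) become the two C–OH carbons, the 6-CH3 carbon becomes ring C2, and pyranone C4 becomes ring C5. Because C4 is the β-carbon of the unsaturated lactone, a vinyl group there makes C2′ a vinylogous Michael terminus.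
4. 6 ← (R)-oct-1-yn-3-ol 1 (stereocentre from the chiral pool) by silylation, acetylide alkylation with 1,5-dibromopentane 3 and Lindlar reduction (sets the Z-alkene); 10 ← triacetic acid lactone 7 by tosylation and Suzuki vinylation.
5. Ring order: the pyranone ring is carried from 7; the benzene ring, the only ring of the target, is formed last, inside the key step, by Claisen-type C-acylation.

Key step: step 6

Remark: side-chain carbons are numbered C1′ (benzylic) to C15′; the target is read as (R) at C10′ and (Z) at C8′=C9′, and (R)-oct-1-yn-3-ol is taken as a purchasable enantiopure building block.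

**Route**

Step 1
Reactants: 1 (R)-oct-1-yn-3-ol
Product: 2 (R)-tert-butyl(dimethyl)(oct-1-yn-3-yloxy)silane
Conditions: TBSCl (1.2 equiv), imidazole (2 equiv), DMF, 0 °C → rt
Reagents that add atoms: tert-butyldimethylsilyl chloride, CC(C)(C)[Si](C)(C)Cl
Why: Standard O-silylation of a secondary alcohol, which does not touch the C–O bond of the stereocentre, so the (R) centre of 1 is carried unchanged.

Step 2
Reactants: 2 (R)-tert-butyl(dimethyl)(oct-1-yn-3-yloxy)silane; 3 1,5-dibromopentane
Product: 5 (R)-[(13-bromotridec-7-yn-6-yl)oxy](tert-butyl)dimethylsilane, via lithium acetylide 4 (not isolated)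
Conditions: n-BuLi (1.05 equiv), THF, −78 °C; then 3 (3 equiv), DMPU, −78 °C → rt
Reagents that add atoms: none
Why: Acetylide alkylation (SN2 at a primary bromide, promoted by DMPU), in which the threefold excess of the dibromide should suppress double alkylation and the stereocentre is not involved.

Step 3
Reactants: 5 (R)-[(13-bromotridec-7-yn-6-yl)oxy](tert-butyl)dimethylsilane
Product: 6 (R,Z)-[(13-bromotridec-7-en-6-yl)oxy](tert-butyl)dimethylsilane
Conditions: H2 (1 atm), Lindlar catalyst, quinoline, hexane/EtOAc, rt
Reagents that add atoms: none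
Why: Lindlar semi-hydrogenation delivers both hydrogens to one face of the alkyne on poisoned palladium and so should set the (Z)-alkene, while the C–Br bond and the silyl ether are inert.

Step 4
Reactants: 7 4-hydroxy-6-methyl-2H-pyran-2-one (triacetic acid lactone)
Product: 8 6-methyl-2-oxo-2H-pyran-4-yl 4-methylbenzenesulfonate
Conditions: TsCl (1.1 equiv), Et3N (1.3 equiv), CH2Cl2, 0 °C → rt
Reagents that add atoms: 4-methylbenzenesulfonyl chloride, Cc1ccc(cc1)S(=O)(=O)Cl
Why: The 4-OH of 7 is a vinylogous carboxylic acid and should be sulfonylated cleanly on oxygen (sulfonate ester formation).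

Step 5
Reactants: 8 6-methyl-2-oxo-2H-pyran-4-yl 4-methylbenzenesulfonate; 9 2-ethenyl-4,4,5,5-tetramethyl-1,3,2-dioxaborolane
Product: 10 4-ethenyl-6-methyl-2H-pyran-2-one
Conditions: PdCl2(dppf) (3 mol %), K2CO3 (2 equiv), THF/H2O 10:1, 55 °C; product kept cold with BHT and used at once
Reagents that add atoms: none
Why: Suzuki–Miyaura coupling, in which the sulfonate on the β-carbon of the unsaturated lactone (a vinylogous acyl sulfonate) should undergo easy oxidative addition and the vinylboronate then transfers the vinyl group.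

Step 6
Reactants: 6 (R,Z)-[(13-bromotridec-7-en-6-yl)oxy](tert-butyl)dimethylsilane; 10 4-ethenyl-6-methyl-2H-pyran-2-one
Product: 14 5-[(8Z,10R)-10-(tert-butyldimethylsilyloxy)pentadec-8-en-1-yl]benzene-1,3-diol, via Grignard reagent 11 (not isolated), via 4-alkyl-2-pyranone 12 (not isolated), via ring-opened keto ester 13 (not isolated)
Conditions: Mg (I2-activated), THF, 45 °C; slow addition to 10 + CuBr·SMe2 (10 mol %), THF, −70 → −30 °C; then NaOMe (5 equiv)/MeOH, 65 °C, Ar; 1 M HCl to pH 4
Reagents that add atoms: none
Why: Proposed new method: the Grignard reagent 11 is transferred to copper and adds in a 1,6-sense to the unsubstituted CH2 terminus of the 4-vinyl group (acceptor C=C–C4=C3–C2=O of the pyranone), which forms the side-chain C2′–C3′ bond and, after protonation, the 4-alkyl-6-methyl-2-pyranone 12; the closest known reaction type is the copper-catalysed 1,6-addition of Grignard reagents to 2,4-dienoates. Methoxide then opens the lactone at C2 to the (Z)-δ-keto enoate 13, whose methyl-ketone enolate attacks the ester carbon in an intramolecular Claisen (Dieckmann-type) condensation; the closest known analogues are the alkoxide cyclisation of 5-oxohexanoates to cyclohexane-1,3-diones and the classical base-induced conversion of pyranone-masked polyketides into orcinol-type phenols. This closes the benzene ring by a 6-(enolendo)-exo-trig closure between the former 6-methyl carbon and the former lactone carbonyl carbon, and the resulting cyclohex-4-ene-1,3-dione should tautomerise at once to the resorcinol(ate). No stereocentre is created, and the (R) centre and (Z)-alkene of 6 are remote from all reacting sites. Site selectivity in the addition (vinyl terminus rather than 1,2-attack at the lactone carbonyl or attack at the substituted C6) rests on soft copper catalysis at low temperature and on the vinyl CH2 being the only unhindered electrophilic terminus. Selectivity in the ring switch rests on reversibility, since O-acylation only returns the pyranone whereas C-acylation is made irreversible by deprotonation of the aromatic product, and the (Z)-enoate geometry needed for closure is inherited from the pyranone ring.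

Step 7
Reactants: 14 5-[(8Z,10R)-10-(tert-butyldimethylsilyloxy)pentadec-8-en-1-yl]benzene-1,3-diol
Product: 15 5-[(8Z,10R)-10-hydroxypentadec-8-en-1-yl]benzene-1,3-diol
Conditions: HF·pyridine, THF/pyridine, 0 °C → rt
Reagents that add atoms: none
Why: Fluoride-driven cleavage of the secondary silyl ether (Si–F bond formation) proceeds at silicon without ionisation at the allylic carbon, so configuration and alkene geometry should be retained.

Step 8
Reactants: 15 5-[(8Z,10R)-10-hydroxypentadec-8-en-1-yl]benzene-1,3-diol
Product: 16 5-[(8Z,10R)-10-acetoxypentadec-8-en-1-yl]-1,3-phenylene diacetate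
Conditions: Ac2O (4 equiv), pyridine, DMAP (5 mol %), CH2Cl2, 0 °C → rt
Reagents that add atoms: acetic anhydride, CC(=O)OC(C)=O
Why: Exhaustive DMAP-catalysed acetylation of the two phenols and the secondary allylic alcohol takes place at oxygen with retention at carbon.

Step 9
Reactants: 16 5-[(8Z,10R)-10-acetoxypentadec-8-en-1-yl]-1,3-phenylene diacetate
Product: 17 (6R,7Z)-15-(3,5-dihydroxyphenyl)pentadec-7-en-6-yl acetate (CNP0315732.1)
Conditions: NH4OAc (10 equiv), MeOH/H2O 4:1, rt
Reagents that add atoms: none
Why: Chemoselective solvolysis of aryl acetates, in which phenoxide is a far better leaving group than a secondary alkoxide, so the two phenolic acetates should be cleaved while the allylic acetate stays.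

**Compound list**

1 | (R)-oct-1-yn-3-ol | CCCCC[C@H](C#C)O | starting material
2 | (R)-tert-butyl(dimethyl)(oct-1-yn-3-yloxy)silane | CCCCC[C@H](C#C)O[Si](C)(C)C(C)(C)C | intermediate
3 | 1,5-dibromopentane | BrCCCCCBr | starting material
4 | [(3R)-3-(tert-butyldimethylsilyloxy)oct-1-yn-1-yl]lithium | CCCCC[C@H](C#C[Li])O[Si](C)(C)C(C)(C)C | intermediate
5 | (R)-[(13-bromotridec-7-yn-6-yl)oxy](tert-butyl)dimethylsilane | CCCCC[C@H](C#CCCCCCBr)O[Si](C)(C)C(C)(C)C | intermediate
6 | (R,Z)-[(13-bromotridec-7-en-6-yl)oxy](tert-butyl)dimethylsilane | CCCCC[C@H](/C=C\CCCCCBr)O[Si](C)(C)C(C)(C)C | intermediate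
7 | 4-hydroxy-6-methyl-2H-pyran-2-one (triacetic acid lactone) | Cc1cc(O)cc(=O)o1 | starting material
8 | 6-methyl-2-oxo-2H-pyran-4-yl 4-methylbenzenesulfonate | Cc1cc(OS(=O)(=O)c2ccc(C)cc2)cc(=O)o1 | intermediate
9 | 2-ethenyl-4,4,5,5-tetramethyl-1,3,2-dioxaborolane | C=CB1OC(C)(C)C(C)(C)O1 | starting material
10 | 4-ethenyl-6-methyl-2H-pyran-2-one | Cc1cc(C=C)cc(=O)o1 | intermediate
11 | [(6Z,8R)-8-(tert-butyldimethylsilyloxy)tridec-6-en-1-yl]magnesium bromide | CCCCC[C@H](/C=C\CCCCC[Mg]Br)O[Si](C)(C)C(C)(C)C | intermediate
12 | 4-[(8Z,10R)-10-(tert-butyldimethylsilyloxy)pentadec-8-en-1-yl]-6-methyl-2H-pyran-2-one | CCCCC[C@H](/C=C\CCCCCCCc1cc(C)oc(=O)c1)O[Si](C)(C)C(C)(C)C | intermediate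
13 | methyl (2Z,11Z,13R)-13-(tert-butyldimethylsilyloxy)-3-(2-oxopropyl)octadeca-2,11-dienoate | CCCCC[C@H](/C=C\CCCCCCC/C(CC(C)=O)=C/C(=O)OC)O[Si](C)(C)C(C)(C)C | intermediate
14 | 5-[(8Z,10R)-10-(tert-butyldimethylsilyloxy)pentadec-8-en-1-yl]benzene-1,3-diol | CCCCC[C@H](/C=C\CCCCCCCc1cc(O)cc(O)c1)O[Si](C)(C)C(C)(C)C | intermediate
15 | 5-[(8Z,10R)-10-hydroxypentadec-8-en-1-yl]benzene-1,3-diol | CCCCC[C@H](/C=C\CCCCCCCc1cc(O)cc(O)c1)O | intermediate
16 | 5-[(8Z,10R)-10-acetoxypentadec-8-en-1-yl]-1,3-phenylene diacetate | CCCCC[C@H](/C=C\CCCCCCCc1cc(OC(C)=O)cc(OC(C)=O)c1)OC(C)=O | intermediate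
17 | (6R,7Z)-15-(3,5-dihydroxyphenyl)pentadec-7-en-6-yl acetate | CCCCC[C@H](/C=C\CCCCCCCc1cc(O)cc(O)c1)OC(C)=O | target

**Step count and risks**

Total steps: 9. Longest linear sequence: 7 (steps 1, 2, 3, 6, 7, 8, 9).

Step 6 (bears the label). What may go wrong: in the first stage the organometallic may attack the lactone carbonyl, or the magnesium enolate may add to unreacted 10 and start oligomerisation. In the second stage the ring-opened dienolate may re-lactonise or condense intermolecularly faster than it undergoes C-acylation. Fallback with known chemistry, setting out from 6 and coming back at 15: commercial methyl 2-(3,5-dihydroxyphenyl)acetate F1 would be silylated on both phenols (TBSCl, imidazole) to methyl 2-[3,5-bis(tert-butyldimethylsilyloxy)phenyl]acetate F2. DIBAL-H reduction would give 2-[3,5-bis(tert-butyldimethylsilyloxy)phenyl]ethan-1-ol F3, and tosylation would give 2-[3,5-bis(tert-butyldimethylsilyloxy)phenyl]ethyl 4-methylbenzenesulfonate F4. The Grignard reagent 11, made from 6 as in step 6, would be coupled with F4 under Li2CuCl4 catalysis (Kochi–Schlosser sp3–sp3 coupling, THF, −20 → 0 °C). This forms the same C2′–C3′ bond on a preformed arene and should give tert-butyl{[(6R,7Z)-15-[3,5-bis(tert-butyldimethylsilyloxy)phenyl]pentadec-7-en-6-yl]oxy}dimethylsilane F5. HF·pyridine would remove all three silyl groups and deliver triol 15, from which steps 8 and 9 follow unchanged.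

Step 5. What may go wrong: hydrolytic loss of the sulfonate or base-induced opening of the pyranone under the aqueous basic coupling conditions, and Diels–Alder dimerisation or polymerisation of the vinylpyranone during isolation. Fallback, setting out from 8 and coming back at 10: the vinyl group would be made by semi-reduction of an alkyne instead of by vinyl transfer. Sonogashira coupling of 8 with ethynyltrimethylsilane (PdCl2(PPh3)2, CuI, i-Pr2NEt, MeCN) should give 6-methyl-4-[(trimethylsilyl)ethynyl]-2H-pyran-2-one F6. Buffered protodesilylation (TBAF, AcOH, THF, 0 °C) should give 4-ethynyl-6-methyl-2H-pyran-2-one F7. Lindlar semi-hydrogenation would then release 10 last, under neutral conditions, as a filtered solution that can go directly into step 6.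

Step 9. What may go wrong: competing solvolysis of the secondary allylic acetate, or incomplete removal of the second aryl acetate, leading to mixtures of partially acetylated material. Fallback, setting out from 14 and coming back at 17: the differentiation would be moved from acetates to silyl ethers. Both phenols of 14 would be silylated (TIPSCl, imidazole, DMF) to tert-butyl{[(6R,7Z)-15-[3,5-bis(triisopropylsilyloxy)phenyl]pentadec-7-en-6-yl]oxy}dimethylsilane F8. Mild acid methanolysis (CSA, MeOH, 0 °C), which spares aryl silyl ethers, should remove only the alkyl TBS group and give (6R,7Z)-15-[3,5-bis(triisopropylsilyloxy)phenyl]pentadec-7-en-6-ol F9. Acetylation (Ac2O, pyridine, DMAP) would give (6R,7Z)-15-[3,5-bis(triisopropylsilyloxy)phenyl]pentadec-7-en-6-yl acetate F10. Buffered fluoride (TBAF, AcOH, THF, 0 °C) would then cleave the two aryl silyl ethers and give 17.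

**Further compounds**

F1 | step 6 | methyl 2-(3,5-dihydroxyphenyl)acetate | COC(=O)Cc1cc(O)cc(O)c1
F2 | step 6 | methyl 2-[3,5-bis(tert-butyldimethylsilyloxy)phenyl]acetate | COC(=O)Cc1cc(O[Si](C)(C)C(C)(C)C)cc(O[Si](C)(C)C(C)(C)C)c1
F3 | step 6 | 2-[3,5-bis(tert-butyldimethylsilyloxy)phenyl]ethan-1-ol | OCCc1cc(O[Si](C)(C)C(C)(C)C)cc(O[Si](C)(C)C(C)(C)C)c1
F4 | step 6 | 2-[3,5-bis(tert-butyldimethylsilyloxy)phenyl]ethyl 4-methylbenzenesulfonate | Cc1ccc(cc1)S(=O)(=O)OCCc1cc(O[Si](C)(C)C(C)(C)C)cc(O[Si](C)(C)C(C)(C)C)c1
F5 | step 6 | tert-butyl{[(6R,7Z)-15-[3,5-bis(tert-butyldimethylsilyloxy)phenyl]pentadec-7-en-6-yl]oxy}dimethylsilane | CCCCC[C@H](/C=C\CCCCCCCc1cc(O[Si](C)(C)C(C)(C)C)cc(O[Si](C)(C)C(C)(C)C)c1)O[Si](C)(C)C(C)(C)C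
F6 | step 5 | 6-methyl-4-[(trimethylsilyl)ethynyl]-2H-pyran-2-one | Cc1cc(C#C[Si](C)(C)C)cc(=O)o1
F7 | step 5 | 4-ethynyl-6-methyl-2H-pyran-2-one | Cc1cc(C#C)cc(=O)o1
F8 | step 9 | tert-butyl{[(6R,7Z)-15-[3,5-bis(triisopropylsilyloxy)phenyl]pentadec-7-en-6-yl]oxy}dimethylsilane | CCCCC[C@H](/C=C\CCCCCCCc1cc(O[Si](C(C)C)(C(C)C)C(C)C)cc(O[Si](C(C)C)(C(C)C)C(C)C)c1)O[Si](C)(C)C(C)(C)C
F9 | step 9 | (6R,7Z)-15-[3,5-bis(triisopropylsilyloxy)phenyl]pentadec-7-en-6-ol | CCCCC[C@H](/C=C\CCCCCCCc1cc(O[Si](C(C)C)(C(C)C)C(C)C)cc(O[Si](C(C)C)(C(C)C)C(C)C)c1)O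
F10 | step 9 | (6R,7Z)-15-[3,5-bis(triisopropylsilyloxy)phenyl]pentadec-7-en-6-yl acetate | CCCCC[C@H](/C=C\CCCCCCCc1cc(O[Si](C(C)C)(C(C)C)C(C)C)cc(O[Si](C(C)C)(C(C)C)C(C)C)c1)OC(C)=O
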